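The leftover is where I started: at 14 min the elm run still held 0.0660 M of E and the cedar run 0.0612 M, from equal charges of E and J but different [X]. The alder run is asked at that same time, so I froze the time and let [X] move.

| flask | E | J | X | time |
|---|---|---|---|---|
| elm | 0.150 M | 0.180 M | 0.0150 M |  |
| cedar | 0.150 M | 0.180 M | 0.0220 M |  |
| alder | 0.150 M | 0.180 M | 0.0310 M | 14 min |

| run | time / min | [E] / M |
|---|---|---|
| elm run | 1.1 | 0.1283 |
| elm run | 3.2 | 0.1033 |
| elm run | 6.2 | 0.0846 |
| elm run | 9.8 | 0.0734 |
| elm run | 14 | 0.0660 |
| cedar run | 1.1 | 0.1207 |
| cedar run | 3.2 | 0.0926 |
| cedar run | 6.2 | 0.0753 |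
| cedar run | 9.8 | 0.0666 |
| cedar run | 14 | 0.0612 |

(each reading ± 4 × 10⁻⁴ M)

- Overall: E + J -> Z, with X as catalyst.
- Constant volume, constant temperature.
- Bound and free are read together.
- "The second partner" is J.
- An order is taken over about fifteen percent of the charge, up and down.

- how the opening rate goes with [X] round the charge of the elm run: the exponent of the rate at two percent of E gone to Z
- E in the alder run at 14 min, as a share of the E charged

My rule was to treat the fall in leftover [E] at fixed time, per unit of ln[X], as nearly constant, and to extend it from cedar to alder. Before taking the number, I asked which inputs it leaned on. The alder estimate is the cedar reading counted 1.90 times, less the elm reading counted 0.895 times, so the cedar reading weighs more. Their scatter carries through as 0.559 % of the charge. The earlier readings don't enter, and the clock cancels, since both readings and the question stand at 14 min. If the rule's constant were off by 10 percent, the estimate would move by 4.298 × 10⁻⁴ M, close to the scatter of one reading.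

So I took the catalyst step, the fall in leftover [E] at 14 min per unit of ln[X], 0.01253 M. Extended to alder, it gave 0.05690 M, or 37.9 % of the charge. For the exponent I had no reckoning of my own.

The forecast gave 0.95 and 38.7 %, a share above mine, and read the steep decay this way: “That points to an approach to equilibrium or to product inhibition.”

The flask gave 0.98 and 38.2 %.

    X + E ⇌ XE, settled at all times (23.20 /M)
    XE + J → Z + X + L (11.10 /M/min)
    2 X → 2 Ek (17.10 /M/min)
    J + L ⇌ JL, settled at all times (250.0 /M)

In the cedar run, XE + J → Z + X + L brought Z to a quarter of the E charged by 1.58 min and to half by 6.30 min, with 2 X → 2 Ek running beside it. Getting from the first of those marks to the second took 4.72 min, longer than the 1.58 min to reach the first. From cedar to alder the catalyst step measured 0.01119 M, against 0.0125 M from elm to cedar.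

Readings and results are simulated for substances that don't exist, and the scatter is random.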